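**Retrosynthetic overview**
- The target comes from its tetra-O-benzyl ether by global hydrogenolysis. The two benzoates come from reductive benzoylation of an o-quinone, so the quinone carbonyls fix the vicinal diester pattern.
- Both biaryl C–C bonds of 3,6-diaryl-4,5-bis(benzyloxy)-o-benzoquinone are cut at once. The forward reaction is a twofold radical C–H arylation of 4,5-bis(benzyloxy)-o-benzoquinone with a 4-(benzyloxy)benzenediazonium salt (new step).
- That o-quinone comes from 3,4-bis(benzyloxy)phenol by IBX ortho-oxygenation, and the phenol from 3,4-bis(benzyloxy)benzaldehyde by Baeyer–Villiger/Dakin oxidation.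
- No ring is built. The central ring is bought as the benzaldehyde, the two outer rings are attached in one flask (C3 first, then C6), and the two benzoyl rings arrive after that.

Assumption: the target has no stereocentre and no stereogenic axis (both outer rings are para-substituted), so it is achiral and no stereocontrol is needed.

**Step 1**
Reactants: 1 3,4-bis(benzyloxy)benzaldehyde
Product: 3 3,4-bis(benzyloxy)phenol, via aryl formate 2 (not isolated)
Conditions: mCPBA (1.3 equiv), CH2Cl2, 0 °C to rt; aq. NaHCO3 wash; then K2CO3 (0.2 equiv), MeOH, rt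
Reagents that add atoms: mCPBA, OOC(=O)c1cccc(Cl)c1
Why: Baeyer–Villiger (Dakin-type) oxidation, in which the electron-rich dialkoxyaryl group migrates in the Criegee adduct and the aryl formate is methanolysed under mild base that leaves the benzyl ethers alone; no stereocentre is formed.

**Step 2**
Reactants: 3 3,4-bis(benzyloxy)phenol
Product: 4 4,5-bis(benzyloxy)cyclohexa-3,5-diene-1,2-dione (4,5-bis(benzyloxy)-o-benzoquinone)
Conditions: IBX (1.1 equiv), DMF, rt, 2 h
Reagents that add atoms: IBX, O=C1OI(=O)(O)c2ccccc12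
Why: IBX ortho-oxygenation of an electron-rich phenol, in which the aryloxy-iodane(V) delivers oxygen intramolecularly to the less hindered ortho carbon (para to the 3-OBn group) and the catechol–iodane(III) collapses to the o-quinone, a stable vinylogous diester.

**Step 3**
Reactants: 5 4-(benzyloxy)aniline
Product: 6 4-(benzyloxy)benzenediazonium tetrafluoroborate
Conditions: NaNO2 (1.05 equiv), 48% aq. HBF4 (2.5 equiv), H2O, 0 °C; filter, reprecipitate from acetone/Et2O
Reagents that add atoms: sodium nitrite, [Na+].[O-]N=O; tetrafluoroboric acid, [H+].F[B-](F)(F)F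
Why: Classical diazotisation of a primary arylamine, whose tetrafluoroborate salt precipitates from cold water and is stable enough to be dried and weighed.

**Step 4**
Reactants: 4 4,5-bis(benzyloxy)-o-benzoquinone; 6 4-(benzyloxy)benzenediazonium tetrafluoroborate (3.0 equiv)
Product: 8 4,5-bis(benzyloxy)-3,6-bis[4-(benzyloxy)phenyl]cyclohexa-3,5-diene-1,2-dione, via monoaryl quinone 7 (not isolated)
Conditions: 6 added over 4 h, Cp*2Fe (5 mol %), NaHCO3 (4 equiv), degassed MeCN, 25 °C, dark
Reagents that add atoms: none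
Why: Proposed new method: a redox-neutral twofold radical C–H arylation of an o-benzoquinone at C3/C6, in which Cp*2Fe reduces 6 to N2 and the 4-(benzyloxy)phenyl radical; this radical adds to the only unsubstituted ring carbon (C3, next to C=O) because the adduct radical is stabilised by the 4-OBn oxygen and the C5=C6–C1=O unit (it is the keto tautomer of a semiquinone); NaHCO3 removes the acidic C3–H, and the aryl-semiquinone radical anion reduces the next molecule of 6 (or Cp*2Fe+), which carries the chain and releases 7; the same cycle at C6–H gives 8 with no external oxidant that could attack the benzyl ethers; the closest known reaction type is the Meerwein-type radical arylation of p-benzoquinones with arenediazonium salts, which has not been shown for o-benzoquinones or for a double arylation flanking a 1,2-dione.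

**Step 5**
Reactants: 8 4,5-bis(benzyloxy)-3,6-bis[4-(benzyloxy)phenyl]-o-benzoquinone
Product: 10 4,5-bis(benzyloxy)-3,6-bis[4-(benzyloxy)phenyl]-1,2-phenylene dibenzoate, via catechol 9 (not isolated)
Conditions: Na2S2O4, THF/H2O, rt; extract under Ar; then BzCl (3 equiv), Et3N (4 equiv), DMAP (10 mol %), CH2Cl2, 0 °C to rt
Reagents that add atoms: benzoyl chloride, O=C(Cl)c1ccccc1
Why: Reductive acylation of a quinone (dithionite reduction, then DMAP-catalysed O-benzoylation), in which only the two oxygens that were quinone carbonyls are free, so the diester is necessarily vicinal.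

**Step 6**
Reactants: 10 4,5-bis(benzyloxy)-3,6-bis[4-(benzyloxy)phenyl]-1,2-phenylene dibenzoate
Product: 11 4,5-dihydroxy-3,6-bis(4-hydroxyphenyl)-1,2-phenylene dibenzoate (target, achiral)
Conditions: H2 (1 atm), 20% Pd(OH)2/C, EtOAc/THF 1:1, rt; filter under Ar
Reagents that add atoms: none
Why: Catalytic hydrogenolysis of four aryl benzyl ethers, to which aryl benzoates are inert in a neutral aprotic medium, and no intramolecular acyl shift can follow because every new OH is meta or para to the ester oxygens.

**Compound list**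
1 | 3,4-bis(benzyloxy)benzaldehyde | O=Cc1ccc(OCc2ccccc2)c(OCc2ccccc2)c1 | starting material
2 | 3,4-bis(benzyloxy)phenyl formate | O=COc1ccc(OCc2ccccc2)c(OCc2ccccc2)c1 | intermediate
3 | 3,4-bis(benzyloxy)phenol | Oc1ccc(OCc2ccccc2)c(OCc2ccccc2)c1 | intermediate
4 | 4,5-bis(benzyloxy)cyclohexa-3,5-diene-1,2-dione | O=C1C=C(OCc2ccccc2)C(OCc2ccccc2)=CC1=O | intermediate
5 | 4-(benzyloxy)aniline | Nc1ccc(OCc2ccccc2)cc1 | starting material
6 | 4-(benzyloxy)benzenediazonium tetrafluoroborate | N#[N+]c1ccc(OCc2ccccc2)cc1.F[B-](F)(F)F | intermediate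
7 | 4,5-bis(benzyloxy)-3-[4-(benzyloxy)phenyl]cyclohexa-3,5-diene-1,2-dione | O=C1C=C(OCc2ccccc2)C(OCc2ccccc2)=C(c2ccc(OCc3ccccc3)cc2)C1=O | intermediate
8 | 4,5-bis(benzyloxy)-3,6-bis[4-(benzyloxy)phenyl]cyclohexa-3,5-diene-1,2-dione | O=C1C(c2ccc(OCc3ccccc3)cc2)=C(OCc2ccccc2)C(OCc2ccccc2)=C(c2ccc(OCc3ccccc3)cc2)C1=O | intermediate
9 | 4,5-bis(benzyloxy)-3,6-bis[4-(benzyloxy)phenyl]benzene-1,2-diol | Oc1c(O)c(-c2ccc(OCc3ccccc3)cc2)c(OCc2ccccc2)c(OCc2ccccc2)c1-c1ccc(OCc2ccccc2)cc1 | intermediate
10 | 4,5-bis(benzyloxy)-3,6-bis[4-(benzyloxy)phenyl]-1,2-phenylene dibenzoate | O=C(Oc1c(OC(=O)c2ccccc2)c(-c2ccc(OCc3ccccc3)cc2)c(OCc2ccccc2)c(OCc2ccccc2)c1-c1ccc(OCc2ccccc2)cc1)c1ccccc1 | intermediate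
11 | 4,5-dihydroxy-3,6-bis(4-hydroxyphenyl)-1,2-phenylene dibenzoate | O=C(Oc1c(OC(=O)c2ccccc2)c(-c2ccc(O)cc2)c(O)c(O)c1-c1ccc(O)cc1)c1ccccc1 | target

Total step count: 6. Longest linear sequence: 5 steps (1 to 3 to 4 to 8 to 10 to 11).

**Steps most likely to fail**

**Step 2 (IBX oxidation).**
- Risk: oxidation at the para carbon with loss of benzyl alcohol would give a p-quinone, and the o-quinone may be over-oxidised.
- Fallback: it sets out from 3 and comes back at 4, replacing direct oxygen transfer with C–H formylation and aryl migration.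
  - Magnesium-mediated ortho-formylation (MgCl2, Et3N, paraformaldehyde, MeCN, reflux) gives 4,5-bis(benzyloxy)-2-hydroxybenzaldehyde F1.
  - Dakin oxidation (H2O2, NaOH, THF/H2O, 0 °C to rt) passes through 4,5-bis(benzyloxy)-2-hydroxyphenyl formate F2 and gives 4,5-bis(benzyloxy)benzene-1,2-diol F3.
  - Ag2O (CH2Cl2, Na2SO4, rt) dehydrogenates this catechol to 4.

**Step 4 (proposed new step).**
- Risk: the aryl radical may abstract benzylic hydrogen or attack C4/C5 ipso, or the reaction may stop at 7.
- Fallback: it uses only known chemistry, sets out from 4 and comes back at 9.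
  - Na2S2O4 reduces 4 to 4,5-bis(benzyloxy)benzene-1,2-diol F3, the same catechol as above.
  - MOMCl/iPr2NEt (CH2Cl2) gives 1,2-bis(benzyloxy)-4,5-bis(methoxymethoxy)benzene F4.
  - NBS (2.1 equiv, MeCN, 0 °C to rt, dark) gives 1,2-bis(benzyloxy)-3,6-dibromo-4,5-bis(methoxymethoxy)benzene F5.
  - Double Suzuki–Miyaura coupling with 4-(benzyloxy)phenylboronic acid (Pd(OAc)2/SPhos, K3PO4, toluene/H2O, 100 °C) gives 2',3',4,4''-tetrakis(benzyloxy)-5',6'-bis(methoxymethoxy)-1,1':4',1''-terphenyl F6.
  - Catalytic HCl in MeOH/THF (50 °C, Ar) removes the MOM groups to give 9, which is benzoylated as in the second half of step 5.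

**Step 6 (fourfold hydrogenolysis).**
- Risk: the two inner benzyl ethers are flanked on both sides and may stall, and the product catechol can oxidise in air on the catalyst.
- Fallback: it sets out from 10 and comes back at 11 by a non-reductive, homogeneous Lewis-acid dealkylation instead of heterogeneous catalysis. BCl3 (8 equiv) with pentamethylbenzene as cation scavenger (CH2Cl2, −78 °C, then MeOH quench) cleaves aryl benzyl ethers while aryl esters survive. No new compound is made.

**Further compounds**
F1 | step 2 | 4,5-bis(benzyloxy)-2-hydroxybenzaldehyde | O=Cc1cc(OCc2ccccc2)c(OCc2ccccc2)cc1O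
F2 | step 2 | 4,5-bis(benzyloxy)-2-hydroxyphenyl formate | O=COc1cc(OCc2ccccc2)c(OCc2ccccc2)cc1O
F3 | step 2 | 4,5-bis(benzyloxy)benzene-1,2-diol | Oc1cc(OCc2ccccc2)c(OCc2ccccc2)cc1O
F4 | step 4 | 1,2-bis(benzyloxy)-4,5-bis(methoxymethoxy)benzene | COCOc1cc(OCc2ccccc2)c(OCc2ccccc2)cc1OCOC
F5 | step 4 | 1,2-bis(benzyloxy)-3,6-dibromo-4,5-bis(methoxymethoxy)benzene | COCOc1c(Br)c(OCc2ccccc2)c(OCc2ccccc2)c(Br)c1OCOC
F6 | step 4 | 2',3',4,4''-tetrakis(benzyloxy)-5',6'-bis(methoxymethoxy)-1,1':4',1''-terphenyl | COCOc1c(OCOC)c(-c2ccc(OCc3ccccc3)cc2)c(OCc2ccccc2)c(OCc2ccccc2)c1-c1ccc(OCc2ccccc2)cc1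
F0 | step 6 | none | none
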